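Everything rests on cutting the two-carbon bridge between the guaiacyl ring and C6 of the tetrahydropyran at its central CH2–CH2 bond. Both carbons are electrophilic in their natural precursors, a vanillyl chloride and the exocyclic C6–CH2–X of a Prins-built pyran, so one polarity is reversed: zinc insertion makes the benzylic carbon nucleophilic, and a nickel-catalysed C(sp3)–C(sp3) Negishi coupling joins it to the primary iodide. The step exploits the exocyclic methylene beside ring oxygen O1: metalation there would expel the ring alkoxide and SN2 is slow, but a nickel/radical pathway is tolerated. The precursor is the complete (2S,4R,6R)-pyran iodide, already carrying the axial C4 acetate and all ring stereocentres.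

Key step: step 6

Remark: 4-(benzyloxy)-3-methoxybenzyl chloride (9) and (R)-epichlorohydrin (3) are taken as catalogue compounds; the free catechol 12 is assumed to need an inert atmosphere during isolation.

Step 1
Reactants: 1 3,4-dihydroxy-5-methoxybenzaldehyde
Product: 2 3,4-bis(benzyloxy)-5-methoxybenzaldehyde
Conditions: BnBr (2.3 equiv), K2CO3, DMF, 60 °C
Reagents that add atoms: benzyl bromide BrCc1ccccc1
Why: Williamson etherification of both phenols leaves the aldehyde untouched and installs benzyl ethers that the last step removes by hydrogenolysis without harming the acetate.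

Step 2
Reactants: 3 (R)-epichlorohydrin
Product: 4 (R)-1-chloropent-4-en-2-ol
Conditions: vinylmagnesium bromide (1.3 equiv), CuI (10 mol %), THF, −40 → −20 °C; then sat. aq NH4Cl
Reagents that add atoms: vinylmagnesium bromide C=C[Mg]Br
Why: Copper-catalysed Grignard opening of the epoxide at its unsubstituted carbon (SN2) does not touch the stereocentre, so (R)-3 should give (R)-4 with the C–Cl bond intact at low temperature.

Step 3
Reactants: 2 3,4-bis(benzyloxy)-5-methoxybenzaldehyde; 4 (R)-1-chloropent-4-en-2-ol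
Product: 6 (2S,4S,6R)-2-[3,4-bis(benzyloxy)-5-methoxyphenyl]-6-(chloromethyl)tetrahydro-2H-pyran-4-ol (all-cis; aryl, OH and CH2Cl equatorial), via pyranyl trifluoroacetate 5 (not isolated)
Conditions: TFA (10 equiv), CH2Cl2, 0 °C → rt; evaporate; then K2CO3 (cat.), MeOH, rt
Reagents that add atoms: trifluoroacetic acid OC(=O)C(F)(F)F (supplies the C4 oxygen)
Why: Prins cyclisation: the (E)-oxocarbenium ion formed from 2 and 4 should close through a chair transition state with the aryl and chloromethyl groups equatorial, so the C6 centre brought in by (R)-4 sets C2 (2,6-cis), and equatorial capture of the C4 cation by trifluoroacetate sets C4 (all-cis), while the electron-withdrawing CH2Cl group disfavours 2-oxonia-Cope side-chain exchange; methanolysis of 5 then frees the alcohol.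

Step 4
Reactants: 6 (2S,4S,6R)-2-[3,4-bis(benzyloxy)-5-methoxyphenyl]-6-(chloromethyl)tetrahydro-2H-pyran-4-ol
Product: 7 (2S,4R,6R)-2-[3,4-bis(benzyloxy)-5-methoxyphenyl]-6-(chloromethyl)tetrahydro-2H-pyran-4-yl acetate (acetate axial, trans to both ring substituents)
Conditions: PPh3 (2 equiv), DIAD (2 equiv), AcOH (2 equiv), THF, 0 °C → rt
Reagents that add atoms: acetic acid CC(=O)O
Why: Mitsunobu reaction: SN2 displacement of the C4 oxyphosphonium by acetate inverts C4, converting the equatorial alcohol directly into the axial acetate of the target.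

Step 5
Reactants: 7 (2S,4R,6R)-2-[3,4-bis(benzyloxy)-5-methoxyphenyl]-6-(chloromethyl)tetrahydro-2H-pyran-4-yl acetate
Product: 8 (2S,4R,6R)-2-[3,4-bis(benzyloxy)-5-methoxyphenyl]-6-(iodomethyl)tetrahydro-2H-pyran-4-yl acetate
Conditions: NaI (10 equiv), butanone, reflux, dark
Reagents that add atoms: sodium iodide [Na+].[I-]
Why: Finkelstein exchange (SN2 at the primary carbon, driven by precipitation of NaCl) gives the iodide needed for nickel activation; no stereocentre is involved and the secondary acetate is inert to iodide.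

Step 6
Reactants: 8 (2S,4R,6R)-2-[3,4-bis(benzyloxy)-5-methoxyphenyl]-6-(iodomethyl)tetrahydro-2H-pyran-4-yl acetate; 9 4-(benzyloxy)-3-methoxybenzyl chloride
Product: 11 (2S,4S,6S)-2-[3,4-bis(benzyloxy)-5-methoxyphenyl]-6-{2-[4-(benzyloxy)-3-methoxyphenyl]ethyl}tetrahydro-2H-pyran-4-yl acetate, via benzylic zinc chloride 10 (not isolated)
Conditions: 9, Zn dust, LiCl, THF, 25 °C; supernatant (1.8 equiv) added slowly to 8, Ni(acac)2 (10 mol %), 4-fluorostyrene (20 mol %), Bu4NI (3 equiv), THF/NMP, −5 °C → rt
Reagents that add atoms: none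
Why: LiCl-promoted zinc insertion into the benzylic C–Cl bond of 9 reverses its polarity to give the benzylic zinc chloride 10, which is decanted from excess zinc so that iodide 8 never meets zinc metal (a β-alkoxy alkylzinc would fragment with ring opening). Nickel(0), formed from Ni(acac)2 and 10, should activate the primary C–I bond of 8 by halogen abstraction and radical recombination, a path indifferent to the β-branching and β-oxygen that retard SN2 chemistry; transmetalation with 10 and reductive elimination, accelerated by the π-acceptor 4-fluorostyrene, then form the benzylic CH2–CH2 bond. The closest known reaction type is the nickel-catalysed alkyl–alkyl Negishi coupling of benzylic zinc halides with primary alkyl iodides in THF/NMP with Bu4NI and a fluorostyrene promoter. No ring is closed and no stereocentre is created; C2, C4 and C6 are untouched because the reacting carbon is the exocyclic methylene, and the axial acetate and benzyl ethers are inert to organozinc reagents. The selectivity needed is cross-coupling over homocoupling of 10 and reductive elimination over β-hydride or β-alkoxide elimination from the alkylnickel intermediate; slow addition of excess 10 at −5 °C, the iodide leaving group and the fluorostyrene ligand are meant to secure it.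

Step 7
Reactants: 11 (2S,4S,6S)-2-[3,4-bis(benzyloxy)-5-methoxyphenyl]-6-{2-[4-(benzyloxy)-3-methoxyphenyl]ethyl}tetrahydro-2H-pyran-4-yl acetate
Product: 12 (2S,4S,6S)-2-(3,4-dihydroxy-5-methoxyphenyl)-6-[2-(4-hydroxy-3-methoxyphenyl)ethyl]tetrahydro-2H-pyran-4-yl acetate
Conditions: H2 (1 atm), 10% Pd/C, EtOAc, rt; filtration under Ar
Reagents that add atoms: none
Why: Catalytic hydrogenolysis cleaves the three aryl benzyl ethers under neutral conditions, under which the acetate and, at 1 atm and room temperature with monitoring, the ring C2–O bond should survive.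

Compound list
1 | 3,4-dihydroxy-5-methoxybenzaldehyde (5-hydroxyvanillin) | O=Cc1cc(O)c(O)c(OC)c1 | starting material
2 | 3,4-bis(benzyloxy)-5-methoxybenzaldehyde | O=Cc1cc(OCc2ccccc2)c(OCc2ccccc2)c(OC)c1 | intermediate
3 | (R)-epichlorohydrin, (R)-2-(chloromethyl)oxirane | ClC[C@H]1CO1 | starting material
4 | (R)-1-chloropent-4-en-2-ol | ClC[C@H](O)CC=C | intermediate
5 | (2S,4S,6R)-2-[3,4-bis(benzyloxy)-5-methoxyphenyl]-6-(chloromethyl)tetrahydro-2H-pyran-4-yl trifluoroacetate (not isolated) | ClC[C@H]1C[C@@H](OC(=O)C(F)(F)F)C[C@@H](c2cc(OCc3ccccc3)c(OCc3ccccc3)c(OC)c2)O1 | intermediate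
6 | (2S,4S,6R)-2-[3,4-bis(benzyloxy)-5-methoxyphenyl]-6-(chloromethyl)tetrahydro-2H-pyran-4-ol | ClC[C@H]1C[C@@H](O)C[C@@H](c2cc(OCc3ccccc3)c(OCc3ccccc3)c(OC)c2)O1 | intermediate
7 | (2S,4R,6R)-2-[3,4-bis(benzyloxy)-5-methoxyphenyl]-6-(chloromethyl)tetrahydro-2H-pyran-4-yl acetate | ClC[C@H]1C[C@H](OC(C)=O)C[C@@H](c2cc(OCc3ccccc3)c(OCc3ccccc3)c(OC)c2)O1 | intermediate
8 | (2S,4R,6R)-2-[3,4-bis(benzyloxy)-5-methoxyphenyl]-6-(iodomethyl)tetrahydro-2H-pyran-4-yl acetate | IC[C@H]1C[C@H](OC(C)=O)C[C@@H](c2cc(OCc3ccccc3)c(OCc3ccccc3)c(OC)c2)O1 | intermediate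
9 | 4-(benzyloxy)-3-methoxybenzyl chloride, 1-(benzyloxy)-4-(chloromethyl)-2-methoxybenzene | COc1cc(CCl)ccc1OCc1ccccc1 | starting material
10 | [4-(benzyloxy)-3-methoxybenzyl]zinc chloride, LiCl complex in THF (not isolated) | COc1cc(C[Zn]Cl)ccc1OCc1ccccc1 | intermediate
11 | (2S,4S,6S)-2-[3,4-bis(benzyloxy)-5-methoxyphenyl]-6-{2-[4-(benzyloxy)-3-methoxyphenyl]ethyl}tetrahydro-2H-pyran-4-yl acetate | COc1cc(CC[C@H]2C[C@H](OC(C)=O)C[C@@H](c3cc(OCc4ccccc4)c(OCc4ccccc4)c(OC)c3)O2)ccc1OCc1ccccc1 | intermediate
12 | (2S,4S,6S)-2-(3,4-dihydroxy-5-methoxyphenyl)-6-[2-(4-hydroxy-3-methoxyphenyl)ethyl]tetrahydro-2H-pyran-4-yl acetate | COc1cc(CC[C@H]2C[C@H](OC(C)=O)C[C@@H](c3cc(O)c(O)c(OC)c3)O2)ccc1O | target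

Total step count: 7. Longest linear sequence: 6 steps (3 → 4 → 6 → 7 → 8 → 11 → 12; equally long from 1).

Steps most likely to fail

Step 6. The benzylic zinc reagent may homocouple faster than it cross-couples, or the alkylnickel intermediate may undergo β-hydride or β-alkoxide elimination with unsaturation or opening of the ring. The fallback keeps the reversed polarity at the benzylic carbon but makes the bond as an alkene. It sets out from 8 and 9 and returns to the route at 12. Iodide 8 would be oxidised by the Kornblum procedure (DMSO, NaHCO3, 100 °C) to the aldehyde (2S,4R,6R)-2-[3,4-bis(benzyloxy)-5-methoxyphenyl]-6-formyltetrahydro-2H-pyran-4-yl acetate F1. Chloride 9 with PPh3 (toluene, reflux) should give [4-(benzyloxy)-3-methoxybenzyl]triphenylphosphonium chloride F2. Wittig olefination of F1 with the ylide of F2 (KOtBu, THF, −78 → 0 °C) should give (2S,4S,6R)-2-[3,4-bis(benzyloxy)-5-methoxyphenyl]-6-{2-[4-(benzyloxy)-3-methoxyphenyl]ethenyl}tetrahydro-2H-pyran-4-yl acetate F3 as an E/Z mixture. Hydrogenation under the conditions of step 7 then saturates the alkene and removes the benzyl groups, giving 12.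

Step 3. Oxocarbenium formation and ring closure may be slow for the donor-substituted aldehyde, allowing acid-induced loss of benzyl ethers or exchange of the aldehyde partner under the protic conditions. The fallback is a segment-coupling Prins cyclisation that generates the oxocarbenium ion without water or free aldehyde. It sets out from 2 and 4 and returns at 6. Pinnick oxidation of 2 (NaClO2, NaH2PO4, 2-methyl-2-butene, t-BuOH/H2O) should give 3,4-bis(benzyloxy)-5-methoxybenzoic acid F4. Steglich esterification with 4 (DCC, DMAP, CH2Cl2) gives (2R)-1-chloropent-4-en-2-yl 3,4-bis(benzyloxy)-5-methoxybenzoate F5. Reductive acetylation (DIBAL-H, CH2Cl2, −78 °C; then Ac2O, pyridine, DMAP) gives the α-acetoxy ether [3,4-bis(benzyloxy)-5-methoxyphenyl]{[(2R)-1-chloropent-4-en-2-yl]oxy}methyl acetate F6 as a mixture of acetal epimers. Ionisation and cyclisation (BF3·OEt2, AcOH, CH2Cl2/hexane, 0 °C) should give the all-cis (2S,4S,6R)-2-[3,4-bis(benzyloxy)-5-methoxyphenyl]-6-(chloromethyl)tetrahydro-2H-pyran-4-yl acetate F7. Methanolysis (K2CO3, MeOH) then gives 6.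

Step 4. E2 elimination of the activated alcohol to a dihydropyran may compete with the axial SN2 attack of the weakly acidic acetic acid, or the inversion may be incomplete. The fallback sets the axial oxygen by reduction instead of substitution. It sets out from 6 and returns at 7. Dess–Martin oxidation (CH2Cl2, rt) should give (2S,6R)-2-[3,4-bis(benzyloxy)-5-methoxyphenyl]-6-(chloromethyl)tetrahydro-4H-pyran-4-one F8. L-Selectride (THF, −78 °C) delivers hydride from the equatorial side to give the axial alcohol (2S,4R,6R)-2-[3,4-bis(benzyloxy)-5-methoxyphenyl]-6-(chloromethyl)tetrahydro-2H-pyran-4-ol F9. Acetylation (Ac2O, pyridine, DMAP) then gives 7.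

Further compounds
F1 | step 6 | (2S,4R,6R)-2-[3,4-bis(benzyloxy)-5-methoxyphenyl]-6-formyltetrahydro-2H-pyran-4-yl acetate | O=C[C@H]1C[C@H](OC(C)=O)C[C@@H](c2cc(OCc3ccccc3)c(OCc3ccccc3)c(OC)c2)O1
F2 | step 6 | [4-(benzyloxy)-3-methoxybenzyl]triphenylphosphonium chloride | COc1cc(C[P+](c2ccccc2)(c2ccccc2)c2ccccc2)ccc1OCc1ccccc1.[Cl-]
F3 | step 6 | (2S,4S,6R)-2-[3,4-bis(benzyloxy)-5-methoxyphenyl]-6-{2-[4-(benzyloxy)-3-methoxyphenyl]ethenyl}tetrahydro-2H-pyran-4-yl acetate (E/Z mixture) | COc1cc(C=C[C@H]2C[C@H](OC(C)=O)C[C@@H](c3cc(OCc4ccccc4)c(OCc4ccccc4)c(OC)c3)O2)ccc1OCc1ccccc1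
F4 | step 3 | 3,4-bis(benzyloxy)-5-methoxybenzoic acid | OC(=O)c1cc(OCc2ccccc2)c(OCc2ccccc2)c(OC)c1
F5 | step 3 | (2R)-1-chloropent-4-en-2-yl 3,4-bis(benzyloxy)-5-methoxybenzoate | ClC[C@H](OC(=O)c1cc(OCc2ccccc2)c(OCc2ccccc2)c(OC)c1)CC=C
F6 | step 3 | [3,4-bis(benzyloxy)-5-methoxyphenyl]{[(2R)-1-chloropent-4-en-2-yl]oxy}methyl acetate (acetal epimers) | ClC[C@H](OC(OC(C)=O)c1cc(OCc2ccccc2)c(OCc2ccccc2)c(OC)c1)CC=C
F7 | step 3 | (2S,4S,6R)-2-[3,4-bis(benzyloxy)-5-methoxyphenyl]-6-(chloromethyl)tetrahydro-2H-pyran-4-yl acetate | ClC[C@H]1C[C@@H](OC(C)=O)C[C@@H](c2cc(OCc3ccccc3)c(OCc3ccccc3)c(OC)c2)O1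
F8 | step 4 | (2S,6R)-2-[3,4-bis(benzyloxy)-5-methoxyphenyl]-6-(chloromethyl)tetrahydro-4H-pyran-4-one | ClC[C@H]1CC(=O)C[C@@H](c2cc(OCc3ccccc3)c(OCc3ccccc3)c(OC)c2)O1
F9 | step 4 | (2S,4R,6R)-2-[3,4-bis(benzyloxy)-5-methoxyphenyl]-6-(chloromethyl)tetrahydro-2H-pyran-4-ol | ClC[C@H]1C[C@H](O)C[C@@H](c2cc(OCc3ccccc3)c(OCc3ccccc3)c(OC)c2)O1
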